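The runs are calculated from invented constants.

Count the free J, not the J charged.

in all of them: G 0.20 M (in portions, 3)
- Tuesday's: J 0.060 M; Z 0.060 M; temperature 78 °C; run made earlier; portions every 40 s
- Sunday's: J 0.090 M; Z 0.060 M; temperature 105 °C; run made earlier; portions every 40 s
- north-east: J 0.120 M; Z 0.0600 M; temperature 65 °C; the portions of G follow each other after 40 s, the first at the start; time 2.0 min
- south: J 0.120 M; Z 0.0600 M; temperature 115 °C; the portions of G follow each other after 40 s, the first at the start; time 2.0 min
- west: J 0.120 M; Z 0.0600 M; temperature 90 °C; the portions of G follow each other after 40 s, the first at the start; time 2.0 min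

| run | time / s | X / % | G / % |
|---|---|---|---|
| Tuesday's | 10.0 | 8.7 | 18.6 |
| Tuesday's | 20.0 | 12.6 | 14.0 |
| Tuesday's | 30.0 | 14.6 | 11.3 |
| Tuesday's | 40.0 | 15.2 | 9.0 |
| Tuesday's | 50.0 | 20.6 | 28.3 |
| Tuesday's | 60.0 | 21.1 | 22.2 |
| Sunday's | 10.0 | 16.9 | 7.3 |
| Sunday's | 12.0 | 17.5 | 6.9 |
| Sunday's | 15.0 | 16.4 | 6.5 |

(readings scatter by 0.5 percentage points)

- the flask with the highest amount of X, in percent of the G charged ("all alike" if they lie within 1.5 percentage points) (north-east / south / west / all alike)
- final X, as a percentage of the G charged, in north-east
- final X, as a percentage of the G charged, in south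
- final X, as a percentage of the G charged, in west

- the earlier runs were read with a standard deviation of 0.5 percentage points

The bench rule takes J as the limiting reagent, so X tops out at [J]/[G] of the charge, 60.0 % for the new recipe. Sunday's run marks the border of that rule. At 15.0 s, with the first portion in (33.3 % of the G charged), X stands at 16.4 % and G at 6.5 %, yet [J] is still 0.0572 M, counting one J in each X.

Between 12.0 s and 15.0 s both X and G fall, while X/G holds at 2.54 and 2.52. This reckoning therefore treats G + J ⇌ X as fast and at equilibrium, with Z outside the count, which is where it differs from the forecast. That gives the half-point, the free [J] at which X equals G, an apparent dissociation constant, reckoned as [J][G]/[X]: 0.0227 M as read at 105 °C.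

The ratio of charged J to half-point is 5.29, but free J shrinks as X forms. With this half-point and no G lost, the new charge holds X at 49.1 %, below the ceiling.

G is also lost. X + G falls short of the first portion by 10 points at 15.0 s in Sunday's run, and by 9.1 points at 40.0 s in Tuesday's run, so the loss per second is greater at 105 °C than at 78 °C. Read the same way at 40.0 s, Tuesday's run has [J] 0.0296 M and a half-point of 0.0175 M at 78 °C, smaller than Sunday's reading, though X there is still climbing from 14.6 % to 15.2 %, so this value is a reading and not an equilibrium. The ground for the pick is this trend of the half-point between the two runs, not the faster loss: a smaller half-point holds more G as X at the same free [J], so this reckoning picks north-east, at 65 °C, the coolest flask.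

The forecast also names north-east, with 41 % there, 22 % in south and 33 % in west, reading the equilibrium as “mildly exothermic, with Z present from the start pushing it back”.

The simulation gives 47.6 % in north-east, the highest, 16.7 % in south and 39.6 % in west.

    G + J ⇌ X (K = 74.0 M⁻¹, k = 1.39 M⁻¹ s⁻¹, Ea = 60.0 kJ mol⁻¹, ΔH = −37.0 kJ mol⁻¹)
    2 G → Q (k = 0.350 M⁻¹ s⁻¹, Ea = 63.0 kJ mol⁻¹)
    G + Z → D (k = 0.0860 M⁻¹ s⁻¹, Ea = 69.0 kJ mol⁻¹)
    G + X → E (k = 0.0137 M⁻¹ s⁻¹, Ea = 82.0 kJ mol⁻¹)
    (constants at 90 °C)

West ends at 2.00 min with G 11.6 %, X 39.6 % and 32 % of its J free, which is [J] 0.0380 M, so its half-point is 0.0112 M. The neighbour of west charged with 0.20 M of J ends with G 9.4 % and 38 % of its J free, [J] 0.0767 M, and its half-point is 0.0120 M, close to west's. In that neighbour, X reaches 60.2 %.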